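## Analysis of the target

Target 25 is (1R,5S,8R,9R)-5-methoxy-9-methyl-3-(prop-2-en-1-yl)-8-(3,4,5-trimethoxyphenyl)-6-oxabicyclo[3.2.2]non-3-ene-2,7-dione. It is a cycloheptenone (C1–C2–C3–C4–C5–C9–C8) whose C1 and C5 are bridged by O6–C7(=O), so that O6, C7, C1, C8, C9 and C5 form a δ-lactone ring. There are four stereocentres. C1 and C5 are bridgeheads and fix each other. C8 (aryl) and C9 (methyl) are trans on the two-carbon bridge, the aryl group pointing away from the enone bridge C2–C3–C4 and the methyl group towards it. The stereochemical problem is therefore the contiguous triad C1–C8–C9 in one absolute sense.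

The sensitive groups are the allylic acyloxy methoxy ketal at C5 (a pseudo-ester), the β-keto lactone at C1 (kept from enolising only by its bridgehead position), the skipped diene formed by the C3 allyl group and the enone, and the electron-rich arene. The synthesis is hard because every carbon of the seven-membered ring is substituted, three oxidation levels (ketone, ketal, lactone) sit on that ring, and an open-chain β-keto acid or β-keto ester stage would risk decarboxylation and loss of the C1 configuration.

The strategy rests on one feature. C5, C9 and C8 correspond to the hydroxymethyl, methine and ester carbons of hydroxy ester 1, and the ring O6–C7–C1–C8–C9–C5 is the ring of lactone 6 with C5 at a lower oxidation level. One bought centre (C9) can thus set C8 and C1 on a six-membered template.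

## Retrosynthetic reasoning

**C2 carbonyl.** The C2 ketone of 25 is taken back to the allylic alcohol 24 and its silyl ether 23. The 1,3-dicarbonyl is thereby revealed only once C1 is a bridgehead. The silyl ether also stops the C2 oxygen from bridging to C5 during ketal formation.

**C5–O6 and C5–OMe bonds.** The pseudo-ester of 23 is cut at C5 to the keto acid 22, which comes from its allyl ester 21. The forward step must capture the C5 ketone as a methoxy ketal with the C1 carboxyl group; the tether allows only one configuration at C5. An allyl ester is chosen so that the acid can be freed under neutral conditions next to an enolisable enone.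

**C4–C5 bond.** The seven-membered ring of 21 is opened between the enone CH and the carbonyl carbon. This gives the carbinol 20 and then the open chain 19, which carries an aldehyde at C5 and a (Z)-alkenyl iodide at C4. The cut is made here because a chromium-mediated Nozaki–Hiyama–Kishi closure tolerates the ester, silyl ether, alkenes and arene, adds only to the aldehyde, and keeps the alkene geometry that the ring needs.

**Lactone template.** Aldehyde 19 comes from hydroxy ester 18, and this from the silylated lactone 16 and the aldol 15. The forward steps open the ring at its acyl–oxygen bond and raise the freed CH2OH carbon to the aldehyde. The lactone carbonyl of 15 is kept as C7 of the target.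

**Aryl–C8 and C1–C2 bonds (key disconnection).** 15 is cut into the unsaturated lactone 6, the aryl Grignard reagent 13 and the iodo-enal 11. Both bonds lie on the lactone ring next to the only bought stereocentre, so a conjugate addition followed by aldol capture of the enolate can set C8 and C1 by 1,2-induction in one flask. No other pair of bonds brings in all the remaining carbons and two stereocentres at once.

**Lactone 6.** The C2–C3 alkene and the ring C–O bond of 6 are cut to the (Z)-enoate 4, then to aldehyde 3, silyl ether 2 and the chiral-pool ester 1. The forward steps need a (Z)-selective olefination that leaves the α-stereocentre of 3 intact.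

**Enal 11 and Grignard 13.** 11 comes from the allylic alcohol 10, and 10 from alkynol 7 and allyl Grignard 8 by directed carbometalation and iodination; this fixes the (Z)-geometry that places iodine cis to the future C2. 13 comes from aryl bromide 12.

## Alternatives that were turned down

**Alternative 1:** Here the C1–C2 and C4–C5 bonds of the target are cut. The enone bridge comes from the cyclopropenone ketal A2, and C1, C8, C9, C5 come from the pyrone ester A1. In the forward key step A1 and A2 combine in a thermal [4+3] cycloaddition across the pyrone diene termini; decarboxylative loss of the lactone bridge then gives the tropone ketal A3.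
- For: one step gives the seven-membered ring with the C7 ester, the C9 methyl group, the C5 methoxy group and the masked C2 ketone in place. The C5 enol ether could later take up the carboxyl group by irreversible addition. On speed of ring construction this route is stronger than the chosen one.
- Against: A3 has no stereocentre and lacks the aryl and allyl groups. The aryl group would have to add to a cross-conjugated trienoate with open regiochemistry (1,4, 1,6 or 1,8). The allyl group would have to go onto an sp2 carbon next to the masked ketone. Three centres would have to be set on a flexible ring by separate reactions, with the absolute sense coming from a catalyst.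
- Comparison: the chosen strategy spends more steps on the ring but takes the absolute configuration from a bought centre and relays it by substrate control.

**Alternative 2:** This cuts the same C4–C5 bond as the chosen ring closure, but with C5 at the acid oxidation level, in the glutaric anhydride A4. In the forward key step the alkenyl iodide is turned into an alkenylchromium species that adds to the distal anhydride carbonyl and gives the bridged lactol A5.
- For: C5 arrives at the ketal oxidation level with O6 attached. There is no α-branched aldehyde to epimerise and no allylic oxidation. On redox economy after the ring closure this route is stronger.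
- Against: A4 has two carbonyl groups, and attack on the proximal one closes a five-membered ring, which is kinetically preferred to the seven-membered closure. Alkenylchromium reagents are chosen for their aldehyde selectivity and add poorly to acyl electrophiles. The bridgehead lactol A5 must then be O-methylated without opening to a keto carboxylate, which methylates on the carboxyl oxygen. Reaching A4 needs the CH2O carbon oxidised to the acid level beside alkenes and an electron-rich arene.
- Comparison: the chosen strategy pays two oxidations and in return has one electrophile of unambiguous reactivity.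

Key step: step 8

Remark: the carbinol centre made in step 8 is drawn as the expected anti-aldol epimer (1S). A minor 1R epimer would run through steps 9–16 in the same way, because this centre becomes the C2 ketone in step 17.
Remark: 20 should form as a mixture of C5 epimers; both give 21, so C5 is left undefined there.

## Route

Step 1
Reactants: 1 methyl (2S)-3-hydroxy-2-methylpropanoate
Product: 2 methyl (2S)-3-[(tert-butyldimethylsilyl)oxy]-2-methylpropanoate
Conditions: TBSCl, imidazole, CH2Cl2, 0 °C → rt
Reagents that add atoms: tert-butyldimethylsilyl chloride, CC(C)(C)[Si](C)(C)Cl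
Why: Standard silylation of a primary alcohol; the stereocentre is not involved.

Step 2
Reactants: 2 methyl (2S)-3-[(tert-butyldimethylsilyl)oxy]-2-methylpropanoate
Product: 3 (2S)-3-[(tert-butyldimethylsilyl)oxy]-2-methylpropanal
Conditions: i-Bu2AlH (1.1 equiv), CH2Cl2, −78 °C
Reagents that add atoms: none
Why: Partial ester reduction through an aluminium hemiacetal that is stable at −78 °C; the α-centre should be kept if the aldehyde is not chromatographed and is used at once.

Step 3
Reactants: 3 (2S)-3-[(tert-butyldimethylsilyl)oxy]-2-methylpropanal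
Product: 4 methyl (2Z,4R)-5-[(tert-butyldimethylsilyl)oxy]-4-methylpent-2-enoate
Conditions: (CF3CH2O)2P(O)CH2CO2Me, KN(SiMe3)2, 18-crown-6, THF, −78 °C
Reagents that add atoms: methyl 2-[bis(2,2,2-trifluoroethoxy)phosphoryl]acetate, COC(=O)CP(=O)(OCC(F)(F)F)OCC(F)(F)F
Why: Still–Gennari olefination; the electron-poor phosphonate with a dissociated potassium ion gives the (Z)-enoate under kinetic control, and the cold, weakly basic medium should not epimerise the α-methyl aldehyde.

Step 4
Reactants: 4 methyl (2Z,4R)-5-[(tert-butyldimethylsilyl)oxy]-4-methylpent-2-enoate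
Product: 6 (5R)-5-methyl-5,6-dihydro-2H-pyran-2-one, via hydroxy (Z)-enoate 5 (not isolated)
Conditions: TsOH·H2O (10 mol%), MeOH, rt; concentrate, then toluene, 50 °C
Reagents that add atoms: none
Why: Acid-catalysed desilylation frees the primary alcohol, which sits cis to the ester across the (Z)-alkene and lactonises by transesterification as methanol is removed; the stereocentre has no acidic hydrogen under these conditions.

Step 5
Reactants: 7 prop-2-yn-1-ol; 8 allylmagnesium bromide
Product: 10 (2Z)-2-(iodomethylidene)pent-4-en-1-ol, via alkenylmagnesium alkoxide chelate 9 (not isolated)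
Conditions: 8 (2.5 equiv), CuI (10 mol%), Et2O, −20 °C → rt; then I2, THF, −40 → 0 °C
Reagents that add atoms: iodine, II
Why: Copper-catalysed carbomagnesiation of a propargylic alkoxide: the alkoxide directs anti addition, the allyl group goes to C2 and magnesium to C3 in a five-membered chelate; iodinolysis with retention places iodine cis to CH2OH, which is the (Z)-isomer.

Step 6
Reactants: 10 (2Z)-2-(iodomethylidene)pent-4-en-1-ol
Product: 11 (2Z)-2-(iodomethylidene)pent-4-enal
Conditions: MnO2 (activated, excess), CH2Cl2, rt, dark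
Reagents that add atoms: none
Why: Selective oxidation of an allylic alcohol on MnO2; the neutral medium should keep the (Z)-iodoalkene and the skipped diene, and the enal is used fresh.

Step 7
Reactants: 12 5-bromo-1,2,3-trimethoxybenzene
Product: 13 (3,4,5-trimethoxyphenyl)magnesium bromide
Conditions: Mg turnings (I2-activated), THF, 50 °C; titrated solution
Reagents that add atoms: magnesium, [Mg]
Why: Grignard formation by magnesium insertion into an aryl bromide; the methoxy groups are inert.

Step 8
Reactants: 6 (5R)-5-methyl-5,6-dihydro-2H-pyran-2-one; 13 (3,4,5-trimethoxyphenyl)magnesium bromide; 11 (2Z)-2-(iodomethylidene)pent-4-enal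
Product: 15 (3R,4R,5R)-3-[(1S,2Z)-1-hydroxy-2-(iodomethylidene)pent-4-en-1-yl]-5-methyl-4-(3,4,5-trimethoxyphenyl)oxan-2-one, via bromomagnesium lactone enolate 14 (not isolated)
Conditions: 13 (1.3 equiv), CuBr·SMe2 (20 mol%), THF/Me2S, −40 °C; then 11 (1.6 equiv), −78 °C; AcOH/THF quench at −78 °C
Reagents that add atoms: none
Why: 13 and CuBr·SMe2 form an arylcopper ate species that transfers its aryl group to C4 of 6 (π-complex, oxidative addition to a trivalent copper intermediate, reductive elimination) and leaves the bromomagnesium enolate 14, which adds 1,2 to aldehyde 11 through a closed six-membered transition state; the closest known reaction type is the three-component conjugate addition–aldol coupling of cyclic enones and unsaturated lactones. No ring is closed; the C4–aryl bond and the C3–carbinol bond are formed. The C4 centre is controlled by the C5 methyl group: the nucleophile enters the half-chair lactone on the face anti to it, as in cuprate additions to 4-substituted cyclohexenones, which gives the 4,5-trans enolate. The C3 centre is controlled by the new aryl group: the aldehyde is taken up on the enolate face opposite to it, which gives the 3,4-trans product. The carbinol centre should follow the anti-aldol course of a ring-locked (E)-enolate (1S as drawn), but it is oxidised in step 17, so this selectivity is not needed. What is needed is 1,2-addition to 11 instead of addition–elimination at its iodine-bearing carbon or proton abstraction from its doubly allylic CH2; a hard magnesium enolate at −78 °C, the α-branched enal and a cold acidic quench (no retro-aldol, no epimerisation at C3) should secure this. 13 is used in slight excess only, so that little free aryl nucleophile is left when 11 is added.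

Step 9
Reactants: 15 (3R,4R,5R)-3-[(1S,2Z)-1-hydroxy-2-(iodomethylidene)pent-4-en-1-yl]-5-methyl-4-(3,4,5-trimethoxyphenyl)oxan-2-one
Product: 16 (3R,4R,5R)-3-[(1S,2Z)-1-[(tert-butyldimethylsilyl)oxy]-2-(iodomethylidene)pent-4-en-1-yl]-5-methyl-4-(3,4,5-trimethoxyphenyl)oxan-2-one
Conditions: TBSOTf, 2,6-lutidine, CH2Cl2, −78 → 0 °C
Reagents that add atoms: tert-butyldimethylsilyl trifluoromethanesulfonate, CC(C)(C)[Si](C)(C)OS(=O)(=O)C(F)(F)F
Why: Silylation of a hindered secondary aldol hydroxyl with a silyl triflate and a non-nucleophilic base; this blocks retro-aldol cleavage and dehydration in the steps that follow.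

Step 10
Reactants: 16 (3R,4R,5R)-3-[(1S,2Z)-1-[(tert-butyldimethylsilyl)oxy]-2-(iodomethylidene)pent-4-en-1-yl]-5-methyl-4-(3,4,5-trimethoxyphenyl)oxan-2-one
Product: 18 prop-2-en-1-yl (2R,3R,4R)-2-[(1S,2Z)-1-[(tert-butyldimethylsilyl)oxy]-2-(iodomethylidene)pent-4-en-1-yl]-5-hydroxy-4-methyl-3-(3,4,5-trimethoxyphenyl)pentanoate, via potassium hydroxy carboxylate 17 (not isolated)
Conditions: KOH (1.05 equiv), THF/H2O, 0 °C → rt; evaporate to dryness; allyl bromide, DMF, 0 °C → rt; crude product used at once
Reagents that add atoms: potassium hydroxide, [K+].[OH-]; allyl bromide, C=CCBr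
Why: Lactone saponification is faster than enolisation at C2, and the carboxylate is alkylated without ever being protonated, so the δ-hydroxy acid that would relactonise is avoided; only the carboxylate is nucleophilic enough to be allylated.

Step 11
Reactants: 18 prop-2-en-1-yl (2R,3R,4R)-2-[(1S,2Z)-1-[(tert-butyldimethylsilyl)oxy]-2-(iodomethylidene)pent-4-en-1-yl]-5-hydroxy-4-methyl-3-(3,4,5-trimethoxyphenyl)pentanoate
Product: 19 prop-2-en-1-yl (2R,3R,4R)-2-[(1S,2Z)-1-[(tert-butyldimethylsilyl)oxy]-2-(iodomethylidene)pent-4-en-1-yl]-4-methyl-5-oxo-3-(3,4,5-trimethoxyphenyl)pentanoate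
Conditions: Dess–Martin periodinane, NaHCO3, CH2Cl2, 0 °C → rt
Reagents that add atoms: none
Why: Dess–Martin oxidation of a primary alcohol under buffered, non-basic conditions, which should leave the α-methyl centre of the new aldehyde and the alkenyl iodide untouched.

Step 12
Reactants: 19 prop-2-en-1-yl (2R,3R,4R)-2-[(1S,2Z)-1-[(tert-butyldimethylsilyl)oxy]-2-(iodomethylidene)pent-4-en-1-yl]-4-methyl-5-oxo-3-(3,4,5-trimethoxyphenyl)pentanoate
Product: 20 prop-2-en-1-yl (1R,2S,6R,7R)-2-[(tert-butyldimethylsilyl)oxy]-5-hydroxy-6-methyl-3-(prop-2-en-1-yl)-7-(3,4,5-trimethoxyphenyl)cyclohept-3-ene-1-carboxylate (C5 epimers)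
Conditions: CrCl2 (8 equiv), NiCl2 (2 mol%), degassed DMSO, rt, 0.005 M
Reagents that add atoms: none
Why: Nozaki–Hiyama–Kishi reaction: zerovalent nickel inserts into the C–I bond with retention of the (Z)-geometry, transmetalation gives an alkenylchromium dichloride that adds only to the aldehyde (7-exo closure), and the cis arrangement of C2 and iodine on the alkene pre-organises the ring; the new C5 centre needs no control because step 13 removes it.

Step 13
Reactants: 20 prop-2-en-1-yl (1R,2S,6R,7R)-2-[(tert-butyldimethylsilyl)oxy]-5-hydroxy-6-methyl-3-(prop-2-en-1-yl)-7-(3,4,5-trimethoxyphenyl)cyclohept-3-ene-1-carboxylate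
Product: 21 prop-2-en-1-yl (1R,2S,6R,7R)-2-[(tert-butyldimethylsilyl)oxy]-6-methyl-5-oxo-3-(prop-2-en-1-yl)-7-(3,4,5-trimethoxyphenyl)cyclohept-3-ene-1-carboxylate
Conditions: Dess–Martin periodinane, NaHCO3, CH2Cl2, 0 °C → rt
Reagents that add atoms: none
Why: Dess–Martin oxidation of a secondary allylic alcohol; both C5 epimers converge on one enone, and the buffered medium should not enolise the C6 methyl centre.

Step 14
Reactants: 21 prop-2-en-1-yl (1R,2S,6R,7R)-2-[(tert-butyldimethylsilyl)oxy]-6-methyl-5-oxo-3-(prop-2-en-1-yl)-7-(3,4,5-trimethoxyphenyl)cyclohept-3-ene-1-carboxylate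
Product: 22 (1R,2S,6R,7R)-2-[(tert-butyldimethylsilyl)oxy]-6-methyl-5-oxo-3-(prop-2-en-1-yl)-7-(3,4,5-trimethoxyphenyl)cyclohept-3-ene-1-carboxylic acid
Conditions: Pd(PPh3)4 (5 mol%), morpholine (3 equiv), THF, rt; NaH2PO4 work-up
Reagents that add atoms: none
Why: Tsuji–Trost deallylation: zerovalent palladium ionises the allyl ester to a π-allylpalladium carboxylate and morpholine takes the allyl group; the neutral conditions should leave the enone, the C6 centre, the C-allyl group (no leaving group) and the silyl ether alone.

Step 15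
Reactants: 22 (1R,2S,6R,7R)-2-[(tert-butyldimethylsilyl)oxy]-6-methyl-5-oxo-3-(prop-2-en-1-yl)-7-(3,4,5-trimethoxyphenyl)cyclohept-3-ene-1-carboxylic acid
Product: 23 (1R,2S,5S,8R,9R)-2-[(tert-butyldimethylsilyl)oxy]-5-methoxy-9-methyl-3-(prop-2-en-1-yl)-8-(3,4,5-trimethoxyphenyl)-6-oxabicyclo[3.2.2]non-3-en-7-one
Conditions: HC(OMe)3 (5 equiv), MeOH, PPTS (20 mol%), rt
Reagents that add atoms: methanol, CO; trimethyl orthoformate, COC(OC)OC
Why: Acid-catalysed pseudo-ester formation from a keto acid: methanol adds reversibly to the C5 ketone, and the hemiketal or methoxy-oxocarbenium ion is captured by the C1 carboxyl group to give the bridged methoxy lactone, while the orthoester removes the water and makes the closure irreversible. The C1 tether allows only the 5S configuration, and the silyl ether is kept on so that the C2 oxygen cannot bridge to C5.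

Step 16
Reactants: 23 (1R,2S,5S,8R,9R)-2-[(tert-butyldimethylsilyl)oxy]-5-methoxy-9-methyl-3-(prop-2-en-1-yl)-8-(3,4,5-trimethoxyphenyl)-6-oxabicyclo[3.2.2]non-3-en-7-one
Product: 24 (1R,2S,5S,8R,9R)-2-hydroxy-5-methoxy-9-methyl-3-(prop-2-en-1-yl)-8-(3,4,5-trimethoxyphenyl)-6-oxabicyclo[3.2.2]non-3-en-7-one
Conditions: HF·pyridine, pyridine/THF, 0 °C → rt
Reagents that add atoms: none
Why: Fluoride-driven cleavage of the Si–O bond in a buffered, non-basic medium; the bridgehead ketal cannot ionise easily, and retro-aldol cleavage would need a bridgehead enolate.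

Step 17
Reactants: 24 (1R,2S,5S,8R,9R)-2-hydroxy-5-methoxy-9-methyl-3-(prop-2-en-1-yl)-8-(3,4,5-trimethoxyphenyl)-6-oxabicyclo[3.2.2]non-3-en-7-one
Product: 25 (1R,5S,8R,9R)-5-methoxy-9-methyl-3-(prop-2-en-1-yl)-8-(3,4,5-trimethoxyphenyl)-6-oxabicyclo[3.2.2]non-3-ene-2,7-dione
Conditions: Dess–Martin periodinane, NaHCO3, CH2Cl2, 0 °C → rt
Reagents that add atoms: none
Why: Dess–Martin oxidation of the allylic C2 alcohol to the enone; the β-keto lactone appears only now, with C1 a bridgehead that cannot epimerise, and the mild conditions should not move the skipped diene.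

## Compound list

1 | methyl (2S)-3-hydroxy-2-methylpropanoate | COC(=O)[C@@H](C)CO | starting material
2 | methyl (2S)-3-[(tert-butyldimethylsilyl)oxy]-2-methylpropanoate | COC(=O)[C@@H](C)CO[Si](C)(C)C(C)(C)C | intermediate
3 | (2S)-3-[(tert-butyldimethylsilyl)oxy]-2-methylpropanal | O=C[C@@H](C)CO[Si](C)(C)C(C)(C)C | intermediate
4 | methyl (2Z,4R)-5-[(tert-butyldimethylsilyl)oxy]-4-methylpent-2-enoate | COC(=O)/C=C\[C@@H](C)CO[Si](C)(C)C(C)(C)C | intermediate
5 | methyl (2Z,4R)-5-hydroxy-4-methylpent-2-enoate | COC(=O)/C=C\[C@@H](C)CO | intermediate (not isolated)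
6 | (5R)-5-methyl-5,6-dihydro-2H-pyran-2-one | O=C1C=C[C@@H](C)CO1 | intermediate
7 | prop-2-yn-1-ol | C#CCO | starting material
8 | allylmagnesium bromide | C=CC[Mg]Br | starting material
9 | 4-(prop-2-en-1-yl)-1-oxa-2-magnesacyclopent-3-ene (alkenylmagnesium alkoxide chelate) | C=CCC1=C[Mg]OC1 | intermediate (not isolated)
10 | (2Z)-2-(iodomethylidene)pent-4-en-1-ol | OC/C(CC=C)=C\I | intermediate
11 | (2Z)-2-(iodomethylidene)pent-4-enal | O=C/C(CC=C)=C\I | intermediate
12 | 5-bromo-1,2,3-trimethoxybenzene | COc1cc(Br)cc(OC)c1OC | starting material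
13 | (3,4,5-trimethoxyphenyl)magnesium bromide | COc1cc([Mg]Br)cc(OC)c1OC | intermediate
14 | bromomagnesium enolate of the 4,5-trans lactone, {[(4R,5R)-5-methyl-4-(3,4,5-trimethoxyphenyl)-5,6-dihydro-4H-pyran-2-yl]oxy}magnesium bromide | Br[Mg]OC1=C[C@H](c2cc(OC)c(OC)c(OC)c2)[C@@H](C)CO1 | intermediate (not isolated)
15 | (3R,4R,5R)-3-[(1S,2Z)-1-hydroxy-2-(iodomethylidene)pent-4-en-1-yl]-5-methyl-4-(3,4,5-trimethoxyphenyl)oxan-2-one | O=C1OC[C@H](C)[C@@H](c2cc(OC)c(OC)c(OC)c2)[C@@H]1[C@H](O)/C(CC=C)=C\I | intermediate
16 | (3R,4R,5R)-3-[(1S,2Z)-1-[(tert-butyldimethylsilyl)oxy]-2-(iodomethylidene)pent-4-en-1-yl]-5-methyl-4-(3,4,5-trimethoxyphenyl)oxan-2-one | O=C1OC[C@H](C)[C@@H](c2cc(OC)c(OC)c(OC)c2)[C@@H]1[C@H](O[Si](C)(C)C(C)(C)C)/C(CC=C)=C\I | intermediate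
17 | potassium (2R,3R,4R)-2-[(1S,2Z)-1-[(tert-butyldimethylsilyl)oxy]-2-(iodomethylidene)pent-4-en-1-yl]-5-hydroxy-4-methyl-3-(3,4,5-trimethoxyphenyl)pentanoate | [K+].[O-]C(=O)[C@@H]([C@H](O[Si](C)(C)C(C)(C)C)/C(CC=C)=C\I)[C@H](c1cc(OC)c(OC)c(OC)c1)[C@@H](C)CO | intermediate (not isolated)
18 | prop-2-en-1-yl (2R,3R,4R)-2-[(1S,2Z)-1-[(tert-butyldimethylsilyl)oxy]-2-(iodomethylidene)pent-4-en-1-yl]-5-hydroxy-4-methyl-3-(3,4,5-trimethoxyphenyl)pentanoate | C=CCOC(=O)[C@@H]([C@H](O[Si](C)(C)C(C)(C)C)/C(CC=C)=C\I)[C@H](c1cc(OC)c(OC)c(OC)c1)[C@@H](C)CO | intermediate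
19 | prop-2-en-1-yl (2R,3R,4R)-2-[(1S,2Z)-1-[(tert-butyldimethylsilyl)oxy]-2-(iodomethylidene)pent-4-en-1-yl]-4-methyl-5-oxo-3-(3,4,5-trimethoxyphenyl)pentanoate | C=CCOC(=O)[C@@H]([C@H](O[Si](C)(C)C(C)(C)C)/C(CC=C)=C\I)[C@H](c1cc(OC)c(OC)c(OC)c1)[C@@H](C)C=O | intermediate
20 | prop-2-en-1-yl (1R,2S,6R,7R)-2-[(tert-butyldimethylsilyl)oxy]-5-hydroxy-6-methyl-3-(prop-2-en-1-yl)-7-(3,4,5-trimethoxyphenyl)cyclohept-3-ene-1-carboxylate (C5 epimers) | C=CCOC(=O)[C@H]1[C@H](O[Si](C)(C)C(C)(C)C)C(CC=C)=CC(O)[C@H](C)[C@H]1c1cc(OC)c(OC)c(OC)c1 | intermediate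
21 | prop-2-en-1-yl (1R,2S,6R,7R)-2-[(tert-butyldimethylsilyl)oxy]-6-methyl-5-oxo-3-(prop-2-en-1-yl)-7-(3,4,5-trimethoxyphenyl)cyclohept-3-ene-1-carboxylate | C=CCOC(=O)[C@H]1[C@H](O[Si](C)(C)C(C)(C)C)C(CC=C)=CC(=O)[C@H](C)[C@H]1c1cc(OC)c(OC)c(OC)c1 | intermediate
22 | (1R,2S,6R,7R)-2-[(tert-butyldimethylsilyl)oxy]-6-methyl-5-oxo-3-(prop-2-en-1-yl)-7-(3,4,5-trimethoxyphenyl)cyclohept-3-ene-1-carboxylic acid | OC(=O)[C@H]1[C@H](O[Si](C)(C)C(C)(C)C)C(CC=C)=CC(=O)[C@H](C)[C@H]1c1cc(OC)c(OC)c(OC)c1 | intermediate
23 | (1R,2S,5S,8R,9R)-2-[(tert-butyldimethylsilyl)oxy]-5-methoxy-9-methyl-3-(prop-2-en-1-yl)-8-(3,4,5-trimethoxyphenyl)-6-oxabicyclo[3.2.2]non-3-en-7-one | C=CCC1=C[C@@]2(OC)OC(=O)[C@@H]([C@@H]1O[Si](C)(C)C(C)(C)C)[C@H](c1cc(OC)c(OC)c(OC)c1)[C@H]2C | intermediate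
24 | (1R,2S,5S,8R,9R)-2-hydroxy-5-methoxy-9-methyl-3-(prop-2-en-1-yl)-8-(3,4,5-trimethoxyphenyl)-6-oxabicyclo[3.2.2]non-3-en-7-one | C=CCC1=C[C@@]2(OC)OC(=O)[C@@H]([C@@H]1O)[C@H](c1cc(OC)c(OC)c(OC)c1)[C@H]2C | intermediate
25 | (1R,5S,8R,9R)-5-methoxy-9-methyl-3-(prop-2-en-1-yl)-8-(3,4,5-trimethoxyphenyl)-6-oxabicyclo[3.2.2]non-3-ene-2,7-dione | C=CCC1=C[C@@]2(OC)OC(=O)[C@@H](C1=O)[C@H](c1cc(OC)c(OC)c(OC)c1)[C@H]2C | target

## Step count and least certain steps

Total: 17 steps. Longest linear sequence: 14 steps (steps 1–4 and 8–17, from 1). The branches to 11 (steps 5 and 6) and 13 (step 7) join at step 8.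

**Step 8 (key step).** The most likely failure is at the aldol stage. Enolate 14 may take a proton from the doubly allylic CH2 of 11, or add to the iodine-bearing carbon with loss of iodide, because 11 is a vinylogous acyl iodide. A warm quench could also bring retro-aldol cleavage and loss of the 3,4-trans relation. Slow copper turnover with the electron-rich aryl Grignard reagent would leave free 13, which consumes 11. The fallback separates the two bond formations. It sets out from 6 and 13: the same copper-mediated addition is quenched with NH4Cl to give (4S,5R)-5-methyl-4-(3,4,5-trimethoxyphenyl)oxan-2-one F1 (the same spatial arrangement; the descriptor at C4 changes with the priorities). F1 is deprotonated with LiN(i-Pr)2 in THF at −78 °C to its lithium enolate F2, which is treated with 11 at −78 °C. Alkylation and aldol reactions of such 4-aryl lactone enolates go anti to the aryl group, so the sequence comes back to the route at 15.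

**Step 15.** The carboxyl group may be esterified by the orthoester faster than the C5 oxocarbenium ion is captured, which would give the normal methyl ester. The conjugated ketone may also form its ketal too slowly. Stronger acid would bring desilylation followed by transannular ketalisation from the C2 oxygen, and enolisation at C6. The fallback stages the event and sets out from 21. The enone is first converted into its dimethyl ketal with HC(OMe)3, MeOH and camphorsulfonic acid while the carboxyl group is still the allyl ester, giving prop-2-en-1-yl (1R,2S,6R,7R)-2-[(tert-butyldimethylsilyl)oxy]-5,5-dimethoxy-6-methyl-3-(prop-2-en-1-yl)-7-(3,4,5-trimethoxyphenyl)cyclohept-3-ene-1-carboxylate F3. Deallylation with Pd(PPh3)4 and morpholine gives the ketal acid F4. PPTS in dry CH2Cl2 then closes the lactone by intramolecular displacement of one methoxy group, in a medium where no esterification is possible, and the sequence comes back at 23.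

**Step 12.** The alkenylchromium species may be protonated before the hindered seven-membered closure occurs. Intermolecular coupling may compete at practical concentration. The chromium alkoxide of one C5 epimer may lactonise onto the ester, and zerovalent nickel may ionise the allyl ester. The fallback replaces the chromium closure by an anionic one and sets out from 16.
- The lactone is opened as in step 10, but carboxylate 17 is alkylated with MeI to give the methyl ester analogue of 18, F5.
- Dess–Martin oxidation gives the aldehyde F6, and NaClO2/NaH2PO4/2-methylbut-2-ene gives the acid F7.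
- Coupling with N,O-dimethylhydroxylamine (carbodiimide, hydroxybenzotriazole) gives the Weinreb amide F8, and Me3SnOH in 1,2-dichloroethane frees the C1 acid to give the amide acid F9.
- F9 is deprotonated with LiN(SiMe3)2 and treated with t-BuLi at −100 °C. Iodine–lithium exchange is faster than any addition, the lithium carboxylate is inert, and the alkenyllithium adds to the Weinreb amide (Parham-type 7-exo closure).
- This gives the enone acid directly, so the sequence comes back at 22 and steps 13 and 14 fall away.

**Step 10.** The δ-hydroxy ester 18 may relactonise to 16 during work-up or on silica, and excess base could allylate the hydroxyl group or cause elimination of the silyloxy group. The fallback never frees the hydroxy ester and sets out from 16. After saponification to 17 and allylation in DMF, imidazole and Et3SiCl are added to the same flask to give the triethylsilyl ether F10. The primary triethylsilyl ether is then oxidised directly under Swern conditions ((COCl)2, DMSO, −78 → −30 °C; Et3N), which leave the secondary tert-butyldimethylsilyl ether untouched, and the sequence comes back at 19.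

Further compounds
F1 | step 8 | (4S,5R)-5-methyl-4-(3,4,5-trimethoxyphenyl)oxan-2-one | O=C1C[C@H](c2cc(OC)c(OC)c(OC)c2)[C@@H](C)CO1
F2 | step 8 | lithium enolate of F1, {[(4R,5R)-5-methyl-4-(3,4,5-trimethoxyphenyl)-5,6-dihydro-4H-pyran-2-yl]oxy}lithium | [Li]OC1=C[C@H](c2cc(OC)c(OC)c(OC)c2)[C@@H](C)CO1
F3 | step 15 | prop-2-en-1-yl (1R,2S,6R,7R)-2-[(tert-butyldimethylsilyl)oxy]-5,5-dimethoxy-6-methyl-3-(prop-2-en-1-yl)-7-(3,4,5-trimethoxyphenyl)cyclohept-3-ene-1-carboxylate | C=CCOC(=O)[C@H]1[C@H](O[Si](C)(C)C(C)(C)C)C(CC=C)=CC(OC)(OC)[C@H](C)[C@H]1c1cc(OC)c(OC)c(OC)c1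
F4 | step 15 | (1R,2S,6R,7R)-2-[(tert-butyldimethylsilyl)oxy]-5,5-dimethoxy-6-methyl-3-(prop-2-en-1-yl)-7-(3,4,5-trimethoxyphenyl)cyclohept-3-ene-1-carboxylic acid | OC(=O)[C@H]1[C@H](O[Si](C)(C)C(C)(C)C)C(CC=C)=CC(OC)(OC)[C@H](C)[C@H]1c1cc(OC)c(OC)c(OC)c1
F5 | step 12 | methyl (2R,3R,4R)-2-[(1S,2Z)-1-[(tert-butyldimethylsilyl)oxy]-2-(iodomethylidene)pent-4-en-1-yl]-5-hydroxy-4-methyl-3-(3,4,5-trimethoxyphenyl)pentanoate | COC(=O)[C@@H]([C@H](O[Si](C)(C)C(C)(C)C)/C(CC=C)=C\I)[C@H](c1cc(OC)c(OC)c(OC)c1)[C@@H](C)CO
F6 | step 12 | methyl (2R,3R,4R)-2-[(1S,2Z)-1-[(tert-butyldimethylsilyl)oxy]-2-(iodomethylidene)pent-4-en-1-yl]-4-methyl-5-oxo-3-(3,4,5-trimethoxyphenyl)pentanoate | COC(=O)[C@@H]([C@H](O[Si](C)(C)C(C)(C)C)/C(CC=C)=C\I)[C@H](c1cc(OC)c(OC)c(OC)c1)[C@@H](C)C=O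
F7 | step 12 | (2R,3R,4R)-4-[(1S,2Z)-1-[(tert-butyldimethylsilyl)oxy]-2-(iodomethylidene)pent-4-en-1-yl]-5-methoxy-2-methyl-5-oxo-3-(3,4,5-trimethoxyphenyl)pentanoic acid | COC(=O)[C@@H]([C@H](O[Si](C)(C)C(C)(C)C)/C(CC=C)=C\I)[C@H](c1cc(OC)c(OC)c(OC)c1)[C@@H](C)C(=O)O
F8 | step 12 | methyl (2R,3R,4R)-2-[(1S,2Z)-1-[(tert-butyldimethylsilyl)oxy]-2-(iodomethylidene)pent-4-en-1-yl]-5-[methoxy(methyl)amino]-4-methyl-5-oxo-3-(3,4,5-trimethoxyphenyl)pentanoate | COC(=O)[C@@H]([C@H](O[Si](C)(C)C(C)(C)C)/C(CC=C)=C\I)[C@H](c1cc(OC)c(OC)c(OC)c1)[C@@H](C)C(=O)N(C)OC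
F9 | step 12 | (2R,3R,4R)-2-[(1S,2Z)-1-[(tert-butyldimethylsilyl)oxy]-2-(iodomethylidene)pent-4-en-1-yl]-5-[methoxy(methyl)amino]-4-methyl-5-oxo-3-(3,4,5-trimethoxyphenyl)pentanoic acid | OC(=O)[C@@H]([C@H](O[Si](C)(C)C(C)(C)C)/C(CC=C)=C\I)[C@H](c1cc(OC)c(OC)c(OC)c1)[C@@H](C)C(=O)N(C)OC
F10 | step 10 | prop-2-en-1-yl (2R,3R,4R)-2-[(1S,2Z)-1-[(tert-butyldimethylsilyl)oxy]-2-(iodomethylidene)pent-4-en-1-yl]-4-methyl-5-[(triethylsilyl)oxy]-3-(3,4,5-trimethoxyphenyl)pentanoate | C=CCOC(=O)[C@@H]([C@H](O[Si](C)(C)C(C)(C)C)/C(CC=C)=C\I)[C@H](c1cc(OC)c(OC)c(OC)c1)[C@@H](C)CO[Si](CC)(CC)CC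
A1 | alternative 1 | methyl 6-methoxy-5-methyl-2-oxo-2H-pyran-3-carboxylate | COC(=O)C1=CC(C)=C(OC)OC1=O
A2 | alternative 1 | 6,6-dimethyl-4,8-dioxaspiro[2.5]oct-1-ene | CC1(C)COC2(C=C2)OC1
A3 | alternative 1 | methyl 10-methoxy-3,3,9-trimethyl-1,5-dioxaspiro[5.6]dodeca-7,9,11-triene-7-carboxylate | COC(=O)C1=CC(C)=C(OC)C=CC12OCC(C)(C)CO2
A4 | alternative 2 | 3-[(Z)-1-(tert-butyldimethylsilyloxy)-2-(iodomethylidene)pent-4-enyl]-5-methyl-4-(3,4,5-trimethoxyphenyl)oxane-2,6-dione | O=C1OC(=O)[C@@H]([C@@H](O[Si](C)(C)C(C)(C)C)/C(CC=C)=C\I)[C@H](c2cc(OC)c(OC)c(OC)c2)[C@H]1C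
A5 | alternative 2 | 2-(tert-butyldimethylsilyloxy)-5-hydroxy-9-methyl-3-(prop-2-enyl)-8-(3,4,5-trimethoxyphenyl)-6-oxabicyclo[3.2.2]non-3-en-7-one | C=CCC1=C[C@@]2(O)OC(=O)[C@@H]([C@H]1O[Si](C)(C)C(C)(C)C)[C@H](c1cc(OC)c(OC)c(OC)c1)[C@H]2C
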